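## Retrosynthetic overview

1. 14 ⇒ 12: the C3=C4/C5–OH allylic alcohol is carried as a 4,5-epoxy-3-ketone and released last by a Wharton transposition.
2. 12 ⇒ 11: cut C1–C9, the bond shared by the four-membered ring (C1, C9, C10, C11) and the nine-membered ring (C1 to C9). Enabling feature: C1 and C9 are 1,4-related through C10 and the quaternary gem-dimethyl carbon C11. The cut therefore leaves one eleven-membered humulane ring in which C1 is the β-carbon of a C1=C2–C3=O enone and C9 can carry a radical precursor.
3. 11 ⇒ 6 + 7 + 8: the dihydropyran ring (O, C8, C15, C1′ and two syncarpyl carbons) comes from a domino Knoevenagel/hetero-Diels–Alder reaction on the exocyclic C8=C15 alkene.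
4. 6 ⇒ zerumbone 1, which already holds all fifteen terpene carbons and the eleven-membered ring. The sequence is reduction, double Shi epoxidation, reoxidation, and epoxide-to-allylic-alcohol isomerisation.
5. Ring order: the syncarpyl ring and the eleven-membered ring are bought, the dihydropyran closes in step 5, and the four-membered ring closes last in step 7. That same bond contracts eleven to nine.

Key step: step 7

Numbering: the terpene carbons keep caryophyllane numbers in every compound. C1 and C9 are the CH atoms of the four-membered ring, C10 its CH2 and C11 its CMe2. C2 is the CH2 next to C1, followed by C3, C4 (bearing Me), C5 (carbinol), C6 and C7. C8 is the spiro carbon, C15 the pyran CH2 and C1′ the CH(isobutyl).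

Assumption: zerumbone, syncarpic acid (drawn as the triketone tautomer) and isovaleraldehyde are taken as catalogue chemicals.

## Route

Step 1
Reactants: 1 zerumbone
Product: 2 (±)-zerumbol
Conditions: NaBH4, CeCl3·7H2O, MeOH, 0 °C
Reagents that add atoms: none
Why: Luche reduction adds hydride 1,2 to the cross-conjugated dienone, which turns C4=C5 from an electron-poor enone alkene into a nucleophilic trisubstituted alkene; the new C3 centre needs no control because step 3 removes it.

Step 2
Reactants: 2 (±)-zerumbol
Product: 3 (4S,5S,8S,9S)-4,5:8,9-diepoxyhumul-1-en-3-ol (both C3 epimers)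
Conditions: L-series Shi ketone (1,2:4,5-di-O-isopropylidene-β-L-erythro-2,3-hexodiulo-2,6-pyranose, 0.6 equiv), KHSO5 (as 2KHSO5·KHSO4·K2SO4), K2CO3, Na2B4O7 buffer pH 10.5, Bu4NHSO4, MeCN/CH2(OMe)2/H2O, 0 °C
Reagents that add atoms: potassium peroxymonosulfate, [K+].[O-]S(=O)(=O)OO
Why: Shi epoxidation by the chiral dioxirane should hit the exposed outer face of the two electron-rich E-trisubstituted alkenes through the spiro transition state, the L-series ketone giving the S,S-epoxide at both sites under reagent control (C5 is the lasting centre, C9 a temporary one), while the disubstituted C1=C2 next to quaternary C11 reacts more slowly.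

Step 3
Reactants: 3 (4S,5S,8S,9S)-4,5:8,9-diepoxyhumul-1-en-3-ol
Product: 4 (4R,5S,8S,9S)-4,5:8,9-diepoxyhumul-1-en-3-one
Conditions: Dess–Martin periodinane, NaHCO3, CH2Cl2, 0 °C to rt
Reagents that add atoms: none
Why: Dess–Martin oxidation under buffer leaves both epoxides intact, merges the two C3 epimers into one compound and restores the C1=C2–C3=O acceptor (the descriptor at C4 changes by priority only).

Step 4
Reactants: 4 (4R,5S,8S,9S)-4,5:8,9-diepoxyhumul-1-en-3-one
Product: 6 (4R,5S,9S)-4,5-epoxy-9-hydroxyhumula-1,8(15)-dien-3-one, via trimethylsilyl ether 5 (not isolated)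
Conditions: TMSOTf, DBU, toluene, −78 to 0 °C; then 1 M aq. citric acid, THF, 0 °C
Reagents that add atoms: trimethylsilyl triflate, C[Si](C)(C)OS(=O)(=O)C(F)(F)F (silyl group of 5 only)
Why: In this silyl-triflate-induced isomerisation of an epoxide to an allylic silyl ether, only the electron-rich 8,9-epoxide should open at tertiary C8 (the 4,5-epoxide is deactivated by the C3 carbonyl) and DBU takes a proton from the unhindered C15 methyl, so the C9–O bond keeps its S configuration; the weakly acidic desilylation avoids transannular oxa-Michael addition of C9–OH to C1.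

Step 5
Reactants: 6 (4R,5S,9S)-4,5-epoxy-9-hydroxyhumula-1,8(15)-dien-3-one; 7 syncarpic acid; 8 isovaleraldehyde
Product: 10 (1′S,4R,5S,8S,9S)-spiro-dihydropyran alcohol, via enetrione 9 (not isolated)
Conditions: ethylenediammonium diacetate (20 mol %), 4 Å MS, toluene, 70 °C
Reagents that add atoms: none
Why: In this domino Knoevenagel/hetero-Diels–Alder reaction of inverse electron demand, 9 should add only to the electron-rich 1,1-disubstituted C8=C15 (C15 to C1′, carbonyl O to C8); C8 is set by peripheral attack anti to C10 with the C9–OH in the outside allylic position hydrogen-bonded to the incoming carbonyl oxygen, and C1′ by the orientation with isobutyl outside and the C9 arm endo, a preference expected to be modest, so the 1′-epimer is removed by chromatography.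

Step 6
Reactants: 10 (1′S,4R,5S,8S,9S)-spiro-dihydropyran alcohol
Product: 11 9-O-(phenoxythiocarbonyl) derivative of 10
Conditions: PhOC(S)Cl, pyridine, DMAP (cat.), CH2Cl2, 0 °C to rt
Reagents that add atoms: O-phenyl chlorothionoformate, ClC(=S)Oc1ccccc1
Why: Thioacylation of the only hydroxyl group (the first half of a Barton–McCombie sequence) installs the radical precursor under weakly basic conditions and touches no stereocentre.

Step 7
Reactants: 11 9-O-(phenoxythiocarbonyl) derivative of 10
Product: 12 (1R,1′S,4R,5S,8S,9S)-4,5-epoxy-3-oxocaryophyllane spiro-dihydropyran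
Conditions: (Me3Si)3SiH (1.3 equiv) and AIBN (0.3 equiv) by syringe pump over 8 h, toluene (2 mM), 90 °C
Reagents that add atoms: none
Why: Proposed new method: the silyl radical adds to the C=S group of 11 and the adduct fragments to the secondary C9 radical, which attacks C1, the β-carbon of the C1=C2–C3=O enone, across the eleven-membered ring; the C2 radical so formed is stabilised by the C3 carbonyl and takes hydrogen from the silane, which carries the chain. The closest known reaction types are Barton–McCombie-initiated Giese cyclisations and 4-exo-trig radical closures onto enones and enoates whose tether carries a gem-dialkyl group, whereas a transannular version in a medium ring has not been described. The four-membered ring C1–C9–C10–C11 closes in the 4-exo-trig mode, and the same bond divides the eleven-membered ring, so the nine-membered ring (C1 to C9) appears by transannular contraction. C1 and C9 should become trans because in the puckered transition state the two ring arms C2 and C8 take opposite faces of the nascent four-membered ring, which is also the more stable fusion of this bicycle. The sense (1R,9S) is controlled by quaternary C8: the new bond forms anti to C8–C15, with the small C8–O bond near the nodal plane of the radical beside C10 and C7 gauche to C1 as the nine-membered ring demands, whereas the other face would press C15 against C10. The step needs C1 to win over every other acceptor and over direct reduction: C4=C5, which would offer a fast 5-exo closure at C5, is masked as the epoxide, attack at C2 is mismatched in polarity, high dilution and slow silane addition hold back reduction, and the C11 gem-dimethyl group together with the carbonyl-stabilised product radical offsets the ring strain.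

Step 8
Reactants: 12 (1R,1′S,4R,5S,8S,9S)-4,5-epoxy-3-oxocaryophyllane spiro-dihydropyran
Product: 14 tomentodione P, via epoxy hydrazone 13 (not isolated)
Conditions: N2H4·H2O, AcOH, MeOH, 0 °C to rt
Reagents that add atoms: hydrazine hydrate, NN.O (nitrogen atoms of 13 only)
Why: In the Wharton transposition hydrazine should condense only at C3 (each syncarpyl carbonyl is shielded by a quaternary CMe2 neighbour and one is a deactivated vinylogous ester); epoxide opening and loss of N2 from the alkenyl diazene place the alkene at C3=C4 and leave C5–OH with its S configuration, and the Z geometry is expected as the low-strain, cis-in-ring alkene of the nine-membered ring.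

## Compound list

1 | zerumbone, (1E,4E,8E)-humula-1,4,8-trien-3-one | O=C1/C=C/C(C)(C)C/C=C(\C)CC/C=C1\C | starting material
2 | (±)-zerumbol, C3 alcohol of 1 | OC1/C=C/C(C)(C)C/C=C(\C)CC/C=C1\C | intermediate
3 | (4S,5S,8S,9S)-4,5:8,9-diepoxyhumul-1-en-3-ol, both C3 epimers | OC1/C=C/C(C)(C)C[C@@H]3O[C@@]3(C)CC[C@@H]2O[C@@]12C | intermediate
4 | (4R,5S,8S,9S)-4,5:8,9-diepoxyhumul-1-en-3-one | O=C1/C=C/C(C)(C)C[C@@H]3O[C@@]3(C)CC[C@@H]2O[C@@]12C | intermediate
5 | 9-O-trimethylsilyl ether of 6 | O=C1/C=C/C(C)(C)C[C@H](O[Si](C)(C)C)C(=C)CC[C@@H]2O[C@@]12C | intermediate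
6 | (4R,5S,9S)-4,5-epoxy-9-hydroxyhumula-1,8(15)-dien-3-one | O=C1/C=C/C(C)(C)C[C@H](O)C(=C)CC[C@@H]2O[C@@]12C | intermediate
7 | syncarpic acid, 2,2,4,4-tetramethylcyclohexane-1,3,5-trione | CC1(C)C(=O)CC(=O)C(C)(C)C1=O | starting material
8 | isovaleraldehyde | CC(C)CC=O | starting material
9 | enetrione, 2-(3-methylbutylidene)-4,4,6,6-tetramethylcyclohexane-1,3,5-trione | CC(C)CC=C1C(=O)C(C)(C)C(=O)C(C)(C)C1=O | intermediate
10 | (1′S,4R,5S,8S,9S)-spiro-dihydropyran alcohol (eleven-membered ring with E-C1=C2–C3=O, 4,5-epoxide, C9–OH, spiro C8) | O=C1/C=C/C(C)(C)C[C@H](O)[C@]3(CC[C@@H]2O[C@@]12C)C[C@H](CC(C)C)C4=C(O3)C(C)(C)C(=O)C(C)(C)C4=O | intermediate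
11 | 9-O-(phenoxythiocarbonyl) derivative of 10 | O=C1/C=C/C(C)(C)C[C@H](OC(=S)Oc5ccccc5)[C@]3(CC[C@@H]2O[C@@]12C)C[C@H](CC(C)C)C4=C(O3)C(C)(C)C(=O)C(C)(C)C4=O | intermediate
12 | (1R,1′S,4R,5S,8S,9S)-4,5-epoxy-3-oxocaryophyllane spiro-dihydropyran (trans-fused four- and nine-membered rings) | O=C1C[C@@H]2[C@H](CC2(C)C)[C@]3(CC[C@@H]4O[C@@]14C)C[C@H](CC(C)C)C5=C(O3)C(C)(C)C(=O)C(C)(C)C5=O | intermediate
13 | C3 hydrazone of 12 | NN=C1C[C@@H]2[C@H](CC2(C)C)[C@]3(CC[C@@H]4O[C@@]14C)C[C@H](CC(C)C)C5=C(O3)C(C)(C)C(=O)C(C)(C)C5=O | intermediate
14 | tomentodione P, (1R,1′S,3Z,5S,8S,9S) | C/C1=C/C[C@@H]2[C@H](CC2(C)C)[C@]2(CC[C@@H]1O)C[C@H](CC(C)C)C1=C(O2)C(C)(C)C(=O)C(C)(C)C1=O | target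

## Step count and risks

Total step count: 8. Longest linear sequence: 8 steps (from 1).

**Steps most likely to fail**

**1. Step 7 (proposed new method).**
- What may go wrong:
  - hydrogen transfer to the C9 radical before ring closure;
  - reopening of the strained ring before the C2 radical is quenched;
  - loss of the pyran by β-scission of the C8–O bond;
  - closure on the wrong face of C9.
- The fallback uses known chemistry only. It sets out from 7 and 8 (enetrione 9 made as in step 5) and comes back at 14.
- Enetrione 9 is generated in the presence of purchased (−)-β-caryophyllene F1 (ethylenediammonium diacetate, toluene, 70 °C). Hetero-Diels–Alder addition to its exocyclic C8=C15 alkene gives the caryophyllene cycloadduct F2.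
- A Schenck ene reaction at the E-C4=C5 alkene (O2, tetraphenylporphyrin, hν, CH2Cl2, 0 °C) gives the (3Z,5S)-allylic hydroperoxide F3, and PPh3 reduces it to 14.
- This gives up the transannular closure, because the four-membered ring is bought with the terpene.

**2. Step 5.**
- What may go wrong:
  - slow cycloaddition of an alkene that is deactivated by its allylic oxygen;
  - attack on the wrong π-face;
  - erosion of endo/exo control at C1′;
  - transannular oxa-Michael addition of C9–OH to C1.

**3. Step 8.**
- What may go wrong:
  - attack of hydrazine on the vinylogous ester;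
  - opening of the epoxide by hydrazine;
  - loss of control over the alkene geometry.
- The fallback is the radical counterpart of the transposition. It sets out from 12 and comes back at 14.
- NaBH4/CeCl3·7H2O (MeOH, −40 °C) reduces only C3 to the epoxy alcohol F4; either C3 epimer serves. 1,1′-Thiocarbonyldiimidazole (DMAP, CH2Cl2, reflux) gives the imidazolylthiocarbonyl derivative F5.
- Bu3SnH/AIBN (toluene, 90 °C) generates the C3 radical. Its neighbouring epoxide opens to C3=C4 and a C5 alkoxy radical, which takes hydrogen to give 14.

## Further compounds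

F1 | step 7 | (−)-β-caryophyllene (purchased) | C/C1=C\CCC(=C)[C@H]2CC(C)(C)[C@@H]2CC1
F2 | step 7 | (1R,1′S,4E,8S,9S)-caryophyllene cycloadduct | C/C1=C\CC[C@]3(C[C@H](CC(C)C)C4=C(O3)C(C)(C)C(=O)C(C)(C)C4=O)[C@H]2CC(C)(C)[C@@H]2CC1
F3 | step 7 | (3Z,5S)-allylic hydroperoxide | C/C1=C/C[C@@H]2[C@H](CC2(C)C)[C@]2(CC[C@@H]1OO)C[C@H](CC(C)C)C1=C(O2)C(C)(C)C(=O)C(C)(C)C1=O
F4 | step 8 | epoxy alcohol, C3 alcohol of 12 | OC1C[C@@H]2[C@H](CC2(C)C)[C@]3(CC[C@@H]4O[C@@]14C)C[C@H](CC(C)C)C5=C(O3)C(C)(C)C(=O)C(C)(C)C5=O
F5 | step 8 | 3-O-(imidazol-1-ylthiocarbonyl) derivative of F4 | S=C(n6ccnc6)OC1C[C@@H]2[C@H](CC2(C)C)[C@]3(CC[C@@H]4O[C@@]14C)C[C@H](CC(C)C)C5=C(O3)C(C)(C)C(=O)C(C)(C)C5=O
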